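## Retrosynthetic overview
1. Target **18** comes from global O-debenzylation of perbenzyl ether **17**. All 15 phenols are carried as benzyl ethers, and the C-1 benzylic alcohol is left free.
2. **17** comes from a proposed new Lewis-acid intramolecular arene–aldehyde hydroxyalkylation of aldehyde **16**. This closes the 6-membered dihydroisocoumarin ring, forms the C1–aryl bond and sets C-1. **16** comes from the dithioacetal **15**.
3. In **15**, three macrocycles are closed by sugar-templated CuTC Ullmann couplings, in this order: the 3,5-(A/B) 11-membered ring, the 2,3-(D/B) 10-membered ring, then the 4,6-HHDP (E/F) 11-membered ring.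
4. The sugar is D-glucose as diacetone glucose, which gives O-3 a unique handle. It is opened to the C-1 diethyl dithioacetal. Every aryl unit comes from 3,4,5-tris(benzyloxy)benzoic acid by iodination.

Ring labels: A = 5-O-aroyl, B = 3-O-aroyl (central ring), D = 2-O-aroyl, E = 4-O-aroyl, F = 6-O-aroyl. Bn = benzyl.

Assumptions:
- The target is a C-glucosidic ellagitannin of the vescalagin/castalagin type. C-1 is R by CIP, taken directly from the SMILES, and C2–C5 are D-gluco.
- The SMILES does not encode biaryl axes, so I assume the natural sense, enforced by the D-gluco tether in each Ullmann ring closure.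
- 2,6-Diiodination of acid **2** works, and O-2 of **10** is much more accessible than O-4, which sits inside the A/B macrocycle.

## Route

**Step 1**
Reactants: **1** 3,4,5-tris(benzyloxy)benzoic acid
Product: **2** 2-iodo-3,4,5-tris(benzyloxy)benzoic acid
Conditions: NIS, cat. TFA, MeCN, 50 °C
Reagents that add atoms: N-iodosuccinimide, O=C1CCC(=O)N1I
Why: Electrophilic aromatic iodination goes at C-2, which is ortho to one OBn and para to another.

**Step 2**
Reactants: **2**
Product: **3** 2,6-diiodo-3,4,5-tris(benzyloxy)benzoic acid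
Conditions: NIS (2.5 equiv), TFA (1 equiv), MeCN, 70 °C
Reagents that add atoms: N-iodosuccinimide, O=C1CCC(=O)N1I
Why: A second SEAr iodination at the remaining activated ortho position gives the doubly halogenated central-ring (B) acid.

**Step 3**
Reactants: **3**; **4** 1,2:5,6-di-O-isopropylidene-α-D-glucofuranose (commercial)
Product: **5** 3-O-(2,6-diiodo-3,4,5-tris(benzyloxy)benzoyl)-1,2:5,6-di-O-isopropylidene-α-D-glucofuranose
Conditions: **3**, (COCl)2, cat. DMF, CH2Cl2; then **4**, DMAP, Et3N, ClCH2CH2Cl, 80 °C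
Reagents that add atoms: none
Why: Acid-chloride acylation of the only free OH (O-3) puts ring B on the sugar. No stereocentre is touched.

**Step 4**
Reactants: **5**
Product: **6** 3-O-aroyl-1,2-O-isopropylidene-α-D-glucofuranose (5,6-diol)
Conditions: 60% aq. AcOH, 40 °C
Reagents that add atoms: none
Why: The terminal 5,6-acetonide is much more labile than the furanose-fused 1,2-acetonide, so this is a selective acetal hydrolysis.

**Step 5**
Reactants: **6**
Product: **7** 6-O-TBDPS derivative of **6** (5-OH free)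
Conditions: TBDPSCl, imidazole, DMF, 0 °C to rt
Reagents that add atoms: TBDPSCl, CC(C)(C)[Si](Cl)(c1ccccc1)c1ccccc1
Why: Primary-selective silylation leaves O-5 as the only free OH.

**Step 6**
Reactants: **7**; **2**
Product: **8** 5-O-(2-iodo-3,4,5-tris(benzyloxy)benzoyl) ester of **7** (ring A)
Conditions: **2**, EDC·HCl, DMAP, CH2Cl2, rt
Reagents that add atoms: none
Why: Steglich esterification of the secondary O-5.

**Step 7**
Reactants: **8**
Product: **9** 3,5-bridged A/B macrolactone, with ring A C-2 bonded to ring B C-2 and one iodine left on ring B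
Conditions: CuTC (4 equiv), NMP, 5 mM, 50–60 °C
Reagents that add atoms: none
Why: Tether-controlled intramolecular Ullmann coupling on the D-gluco furanose template. The cis-disposed 3-O and C4–C5 arms fix the axial sense, and only ring A's iodide has a partner on ring B.

**Step 8**
Reactants: **9**
Product: **10** open-chain 6-O-TBDPS-D-glucose diethyl dithioacetal bearing the 3,5-A/B macrolactone, with O-2 and O-4 free
Conditions: EtSH (15 equiv), BF3·OEt2, CH2Cl2, 0 °C to rt
Reagents that add atoms: ethanethiol, CCS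
Why: Fischer-type dithioacetalisation cleaves the acetonide and opens the furanose. It masks C-1 as an aldehyde equivalent and leaves the C2–C5 configuration untouched.

**Step 9**
Reactants: **10**; **2**
Product: **11** 2-O-(2-iodoaroyl) ester (ring D) of **10**, with O-4 free
Conditions: **2**, 2,4,6-Cl3C6H2COCl, Et3N, THF; then **10**, DMAP, toluene, rt
Reagents that add atoms: none
Why: Yamaguchi esterification at the accessible O-2. O-4 is shielded by the flanking A/B bridge.

**Step 10**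
Reactants: **11**
Product: **12** 2,3-bridged D/B biaryl, giving the second macrolactone and a bis-macrocyclic NHTP core with no iodine left
Conditions: CuTC (4 equiv), NMP, 5 mM, 60 °C
Reagents that add atoms: none
Why: Second tether-directed Ullmann coupling, between ring D C-2 and the remaining ring B C-iodide. The template sets the D/B axis.

**Step 11**
Reactants: **12**
Product: **13** the 4,6-diol, with O-4 and O-6 free
Conditions: HF·pyridine, pyridine, THF, 0 °C to rt
Reagents that add atoms: none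
Why: Buffered fluoride removes the silyl ether without acyl migration.

**Step 12**
Reactants: **13**; **2** (3 equiv)
Product: **14** 4,6-bis(2-iodo-3,4,5-tris(benzyloxy)benzoate) (rings E and F)
Conditions: **2**, 2,4,6-Cl3C6H2COCl, Et3N, THF; then **13**, DMAP, toluene, 60 °C
Reagents that add atoms: none
Why: Yamaguchi double esterification; O-6 is primary and O-4 is forced with the mixed anhydride.

**Step 13**
Reactants: **14**
Product: **15** 4,6-HHDP-bridged tris-macrocyclic dithioacetal (perbenzyl)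
Conditions: CuTC (3 equiv), NMP, 5 mM, 60 °C
Reagents that add atoms: none
Why: Ullmann closure of the 4,6-HHDP ring. The D-gluco 4,6-tether gives the (S)-HHDP axis, as in corilagin-type syntheses.

**Step 14**
Reactants: **15**
Product: **16** C-1 aldehyde (perbenzyl)
Conditions: HgCl2, CaCO3, MeCN/H2O 4:1, 40 °C
Reagents that add atoms: water, O
Why: Hg(II)-promoted dithioacetal hydrolysis under neutral CaCO3 buffering, which avoids β-acyloxy elimination and C-2 epimerisation of the α-acyloxy aldehyde.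

**Step 15**
Reactants: **16**
Product: **17** perbenzyl target (1R)-C-1 alcohol, with the dihydroisocoumarin ring closed at C1–aryl
Conditions: Sc(OTf)3 (20 mol%), HFIP/CH2Cl2 1:9, 4 Å MS, 0 °C to rt
Reagents that add atoms: none
Why: Proposed new method: Sc(III) chelates the C-1 aldehyde oxygen and the O-2 ester carbonyl, and HFIP stabilises the Wheland intermediate, so the ring-D C–H ortho to the O-2 ester (activated by two flanking OBn groups) attacks C-1 in a 6-membered, Friedel–Crafts-type hydroxyalkylation that sets C-1. In the rigid NHTP macrocycle only the Re face of C-1 is reachable, giving (1R) with OH cis to C-3 on the new ring. The closest known reactions are intramolecular arene–aldehyde hydroxyalkylations forming 4-hydroxy-3,4-dihydroisocoumarins, and the biosynthetic C-glucosidation. Neither is known for polybenzyloxy-galloyl esters attacking an acyclic polyacyloxy aldose.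

**Step 16**
Reactants: **17**
Product: **18** target
Conditions: H2 (1 atm), Pd(OH)2/C, THF/MeOH 1:1, rt
Reagents that add atoms: none (H2 only)
Why: Hydrogenolysis removes all 15 aryl benzyl ethers. The electron-poor, ester-flanked C-1 benzylic alcohol and the lactones survive at rt under neutral conditions, and no stereocentre is affected.

## Compound list
1 | 3,4,5-tris(benzyloxy)benzoic acid | OC(=O)c1cc(OCc9ccccc9)c(OCc9ccccc9)c(OCc9ccccc9)c1 | starting material
2 | 2-iodo-3,4,5-tris(benzyloxy)benzoic acid | OC(=O)c1cc(OCc9ccccc9)c(OCc9ccccc9)c(OCc9ccccc9)c1I | intermediate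
3 | 2,6-diiodo-3,4,5-tris(benzyloxy)benzoic acid | OC(=O)c1c(I)c(OCc9ccccc9)c(OCc9ccccc9)c(OCc9ccccc9)c1I | intermediate
4 | 1,2:5,6-di-O-isopropylidene-α-D-glucofuranose | CC1(C)OC[C@@H](O1)[C@H]2O[C@@H]3OC(C)(C)O[C@@H]3[C@H]2O | starting material
5 | 3-O-(2,6-diiodo-tri-O-benzylgalloyl) diacetonide | CC1(C)OC[C@@H](O1)[C@H]2O[C@@H]3OC(C)(C)O[C@@H]3[C@H]2OC(=O)c4c(I)c(OCc9ccccc9)c(OCc9ccccc9)c(OCc9ccccc9)c4I | intermediate
6 | 5,6-diol (1,2-acetonide, 3-O-diiodoaroyl) | OC[C@@H](O)[C@H]2O[C@@H]3OC(C)(C)O[C@@H]3[C@H]2OC(=O)c4c(I)c(OCc9ccccc9)c(OCc9ccccc9)c(OCc9ccccc9)c4I | intermediate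
7 | 6-O-TBDPS derivative of 6 | CC(C)(C)[Si](c8ccccc8)(c8ccccc8)OC[C@@H](O)[C@H]2O[C@@H]3OC(C)(C)O[C@@H]3[C@H]2OC(=O)c4c(I)c(OCc9ccccc9)c(OCc9ccccc9)c(OCc9ccccc9)c4I | intermediate
8 | 5-O-(2-iodo-tri-O-benzylgalloyl) ester of 7 | CC(C)(C)[Si](c8ccccc8)(c8ccccc8)OC[C@@H](OC(=O)c6cc(OCc9ccccc9)c(OCc9ccccc9)c(OCc9ccccc9)c6I)[C@H]2O[C@@H]3OC(C)(C)O[C@@H]3[C@H]2OC(=O)c4c(I)c(OCc9ccccc9)c(OCc9ccccc9)c(OCc9ccccc9)c4I | intermediate
9 | 3,5-bridged A/B biaryl macrolactone | CC(C)(C)[Si](c8ccccc8)(c8ccccc8)OC[C@@H](OC(=O)c6cc(OCc9ccccc9)c(OCc9ccccc9)c(OCc9ccccc9)c67)[C@H]2O[C@@H]3OC(C)(C)O[C@@H]3[C@H]2OC(=O)c4c(I)c(OCc9ccccc9)c(OCc9ccccc9)c(OCc9ccccc9)c47 | intermediate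
10 | open-chain dithioacetal with free O-2 and O-4 | CCSC(SCC)[C@H](O)[C@@H](OC(=O)c4c(I)c(OCc9ccccc9)c(OCc9ccccc9)c(OCc9ccccc9)c47)[C@H](O)[C@H](OC(=O)c6cc(OCc9ccccc9)c(OCc9ccccc9)c(OCc9ccccc9)c67)CO[Si](c8ccccc8)(c8ccccc8)C(C)(C)C | intermediate
11 | 2-O-(2-iodoaroyl) ester of 10 | CCSC(SCC)[C@H](OC(=O)c2cc(OCc9ccccc9)c(OCc9ccccc9)c(OCc9ccccc9)c2I)[C@@H](OC(=O)c4c(I)c(OCc9ccccc9)c(OCc9ccccc9)c(OCc9ccccc9)c47)[C@H](O)[C@H](OC(=O)c6cc(OCc9ccccc9)c(OCc9ccccc9)c(OCc9ccccc9)c67)CO[Si](c8ccccc8)(c8ccccc8)C(C)(C)C | intermediate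
12 | D/B-coupled bis-macrocycle (NHTP core) | CCSC(SCC)[C@H](OC(=O)c2cc(OCc9ccccc9)c(OCc9ccccc9)c(OCc9ccccc9)c23)[C@@H](OC(=O)c4c3c(OCc9ccccc9)c(OCc9ccccc9)c(OCc9ccccc9)c47)[C@H](O)[C@H](OC(=O)c6cc(OCc9ccccc9)c(OCc9ccccc9)c(OCc9ccccc9)c67)CO[Si](c8ccccc8)(c8ccccc8)C(C)(C)C | intermediate
13 | 4,6-diol of 12 (desilylated) | CCSC(SCC)[C@H](OC(=O)c2cc(OCc9ccccc9)c(OCc9ccccc9)c(OCc9ccccc9)c23)[C@@H](OC(=O)c4c3c(OCc9ccccc9)c(OCc9ccccc9)c(OCc9ccccc9)c47)[C@H](O)[C@H](OC(=O)c6cc(OCc9ccccc9)c(OCc9ccccc9)c(OCc9ccccc9)c67)CO | intermediate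
14 | 4,6-bis(2-iodoaroyl) ester | CCSC(SCC)[C@H](OC(=O)c2cc(OCc9ccccc9)c(OCc9ccccc9)c(OCc9ccccc9)c23)[C@@H](OC(=O)c4c3c(OCc9ccccc9)c(OCc9ccccc9)c(OCc9ccccc9)c47)[C@H](OC(=O)c%10cc(OCc9ccccc9)c(OCc9ccccc9)c(OCc9ccccc9)c%10I)[C@H](OC(=O)c6cc(OCc9ccccc9)c(OCc9ccccc9)c(OCc9ccccc9)c67)COC(=O)c%11cc(OCc9ccccc9)c(OCc9ccccc9)c(OCc9ccccc9)c%11I | intermediate
15 | tris-macrocyclic dithioacetal (perbenzyl) | CCSC(SCC)[C@H](OC(=O)c2cc(OCc9ccccc9)c(OCc9ccccc9)c(OCc9ccccc9)c23)[C@@H](OC(=O)c4c3c(OCc9ccccc9)c(OCc9ccccc9)c(OCc9ccccc9)c47)[C@H](OC(=O)c%10cc(OCc9ccccc9)c(OCc9ccccc9)c(OCc9ccccc9)c%10%11)[C@H](OC(=O)c6cc(OCc9ccccc9)c(OCc9ccccc9)c(OCc9ccccc9)c67)COC(=O)c%12cc(OCc9ccccc9)c(OCc9ccccc9)c(OCc9ccccc9)c%12%11 | intermediate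
16 | C-1 aldehyde (perbenzyl) | O=C[C@H](OC(=O)c2cc(OCc9ccccc9)c(OCc9ccccc9)c(OCc9ccccc9)c23)[C@@H](OC(=O)c4c3c(OCc9ccccc9)c(OCc9ccccc9)c(OCc9ccccc9)c47)[C@H](OC(=O)c%10cc(OCc9ccccc9)c(OCc9ccccc9)c(OCc9ccccc9)c%10%11)[C@H](OC(=O)c6cc(OCc9ccccc9)c(OCc9ccccc9)c(OCc9ccccc9)c67)COC(=O)c%12cc(OCc9ccccc9)c(OCc9ccccc9)c(OCc9ccccc9)c%12%11 | intermediate
17 | perbenzyl target (15 OBn, C-1 OH) | O=C1OC[C@H]2OC(=O)c3cc(OCc%13ccccc%13)c(OCc%13ccccc%13)c(OCc%13ccccc%13)c3-c3c(OCc%13ccccc%13)c(OCc%13ccccc%13)c(OCc%13ccccc%13)c4c3C(=O)O[C@H]([C@H]3OC(=O)c5c-4c(OCc%13ccccc%13)c(OCc%13ccccc%13)c(OCc%13ccccc%13)c5[C@H]3O)[C@@H]2OC(=O)c2cc(OCc%13ccccc%13)c(OCc%13ccccc%13)c(OCc%13ccccc%13)c2-c2c1cc(OCc%13ccccc%13)c(OCc%13ccccc%13)c2OCc%13ccccc%13 | intermediate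
18 | target (CID 12302513) | O=C1OC[C@H]2OC(=O)c3cc(O)c(O)c(O)c3-c3c(O)c(O)c(O)c4c3C(=O)O[C@H]([C@H]3OC(=O)c5c-4c(O)c(O)c(O)c5[C@H]3O)[C@@H]2OC(=O)c2cc(O)c(O)c(O)c2-c2c1cc(O)c(O)c2O | target

## Totals
Total steps: 16. Longest linear sequence: 16 (1→2→3→5→6→7→8→9→10→11→12→13→14→15→16→17→18, counting the acid-preparation steps). Counted from commercial diacetone glucose (**4**), it is 14.

## Three steps most likely to fail
1. **Step 15 (proposed new hydroxyalkylation).** It may give the wrong C-1 epimer, low conversion, or partial debenzylation or C-2 epimerisation under Lewis acid.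
   - Fallback: change the bond-forming logic to an intramolecular Nozaki–Hiyama–Kishi aryl–aldehyde coupling (CrCl2/NiCl2, DMF).
   - Use 2-iodo-6-bromo-tribenzyloxybenzoic acid for ring D in Step 9, so the CuTC steps consume only the iodide and the b6-Br survives to the NHK step.
   - If the C-1 epimer is wrong, correct it by oxidation (Dess–Martin) and reduction of the resulting ketone.
2. **Step 10 (D/B Ullmann, 10-membered ring).** The ring is strained, with competing homocoupling or protodeiodination.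
   - Fallback: switch to intramolecular Suzuki–Miyaura coupling.
   - Introduce ring D as the 2-Bpin aroyl ester in Step 9, then close onto ring B's iodide with Pd2(dba)3/SPhos/K3PO4.
3. **Step 9 (O-2 vs O-4 regioselectivity and acyl migration).**
   - Fallback: make the regiochemistry unambiguous with protecting groups. After Step 8, remove TBDPS (HF·pyridine) and form the 4,6-O-benzylidene acetal (PhCH(OMe)2, CSA). This leaves O-2 as the only free OH.
   - Then acylate O-2, run the Ullmann coupling, and remove the benzylidene by mild aqueous acid before Step 12.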